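**Retrosynthetic overview**

1. The last disconnections are the thirteen O-benzyl groups and the upper C4–C8 interflavan bond, which leads back to a 4-methoxyflavan electrophile (top unit) and a benzylated dimer nucleophile (middle + bottom units).
2. Key disconnection: ring C of the middle unit is opened at C4–C4a and, in the same operation, C4 is cut from C8 of the bottom unit, giving an acyclic (2S,3R)-2-benzyloxy-3-aryl-3-aryloxypropanal and tetra-O-benzyl-(−)-epicatechin.
3. Enabling feature: C4 of the middle unit is a methine bonded to two electron-rich aryl carbons (its own C4a, ortho to O1 on the phloroglucinol-type ring A, and C8 of ring A of the bottom unit), so it is a masked aldehyde carbon that both rings can arylate in turn. C4a sits 1,5 to it through O1–C2–C3, the two ortho carbons of the 3,5-dibenzyloxyphenyl ether are equivalent, and the C3 oxygen cis to the C2 aryl steers the second arene to the 4β face.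
4. Both aldehydes (top and middle series) come from an Evans syn-glycolate aldol (C2/C3 pair), Weinreb transamidation, Pd-catalysed O-arylation with retention (O1–C8a bond) and iBu2AlH reduction.
5. Ring order: rings A and B are bought as arenes and the bottom unit is natural (−)-epicatechin; ring C of the top unit is closed first (step 6), ring C of the middle unit last (step 12).

Key step: step 12

Remark: the target is read as (−)-epiafzelechin-(4β→8)-(−)-epicatechin-(4β→8)-(−)-epicatechin; each flavan unit is 2R,3R (2,3-cis) and each interflavan bond is trans to the neighbouring C3 oxygen.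

**Route**

Step 1
Reactants: 1 (4S)-4-benzyl-1,3-oxazolidin-2-one; 2 (benzyloxy)acetyl chloride
Product: 3 (4S)-4-benzyl-3-[(benzyloxy)acetyl]-1,3-oxazolidin-2-one
Conditions: n-BuLi, THF, −78 °C; then 2, −78 → 0 °C
Reagents that add atoms: none
Why: N-acylation of the lithiated oxazolidinone by the acid chloride (standard loading of an Evans auxiliary); no stereocentre is touched.

Step 2
Reactants: 3 (4S)-4-benzyl-3-[(benzyloxy)acetyl]-1,3-oxazolidin-2-one; 4 4-(benzyloxy)benzaldehyde
Product: 5 (4S)-4-benzyl-3-[(2S,3R)-2-(benzyloxy)-3-[4-(benzyloxy)phenyl]-3-hydroxypropanoyl]-1,3-oxazolidin-2-one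
Conditions: Bu2BOTf, Et3N, CH2Cl2, −78 → 0 °C; 4, −78 → 0 °C; then pH 7 buffer, MeOH, H2O2, 0 °C
Reagents that add atoms: none
Why: Evans syn-glycolate aldol: the Z-boron enolate reacts through a closed Zimmerman–Traxler chair whose enolate face is fixed by the 4-benzyl group of the auxiliary, so the carbinol carbon (future C2 of the top unit) and the benzyloxy carbon (future C3) should be set together as the syn (2S,3R) pair that maps onto a 2,3-cis flavan-3-ol.

Step 3
Reactants: 5 (4S)-4-benzyl-3-[(2S,3R)-2-(benzyloxy)-3-[4-(benzyloxy)phenyl]-3-hydroxypropanoyl]-1,3-oxazolidin-2-one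
Product: 6 (2S,3R)-2-(benzyloxy)-3-[4-(benzyloxy)phenyl]-3-hydroxy-N-methoxy-N-methylpropanamide
Conditions: MeNH(OMe)·HCl, AlMe3, CH2Cl2, −20 → 0 °C; aq. HCl work-up
Reagents that add atoms: N,O-dimethylhydroxylamine hydrochloride (CNOC.Cl)
Why: Aluminium-amide transamidation of an Evans aldol adduct to the Weinreb amide, assisted by the free β-hydroxyl; both stereocentres stay untouched and the amide should resist retro-aldol cleavage far better than the imide in the next, basic step.

Step 4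
Reactants: 6 (2S,3R)-2-(benzyloxy)-3-[4-(benzyloxy)phenyl]-3-hydroxy-N-methoxy-N-methylpropanamide; 7 1,3-bis(benzyloxy)-5-bromobenzene
Product: 8 (2S,3R)-2-(benzyloxy)-3-[4-(benzyloxy)phenyl]-3-[3,5-bis(benzyloxy)phenoxy]-N-methoxy-N-methylpropanamide
Conditions: [Pd(allyl)Cl]2 (cat.), RockPhos (cat.), Cs2CO3, toluene, 90 °C
Reagents that add atoms: none
Why: Buchwald-type Pd-catalysed C–O cross-coupling of a secondary alcohol with an aryl bromide; the aryl–O bond is made and the carbinol C–O bond is never broken, so the benzylic centre keeps its configuration, which is the retention a 2,3-cis flavan requires from a syn aldol (a Mitsunobu etherification would invert it).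

Step 5
Reactants: 8 (2S,3R)-2-(benzyloxy)-3-[4-(benzyloxy)phenyl]-3-[3,5-bis(benzyloxy)phenoxy]-N-methoxy-N-methylpropanamide
Product: 9 (2S,3R)-2-(benzyloxy)-3-[4-(benzyloxy)phenyl]-3-[3,5-bis(benzyloxy)phenoxy]propanal
Conditions: iBu2AlH (DIBAL-H), THF, −78 °C; aq. KNaC4H4O6 work-up; used crude
Reagents that add atoms: none
Why: Weinreb amide reduction: the chelated tetrahedral aluminium adduct should survive at −78 °C and release the aldehyde only on work-up, which avoids over-reduction and epimerization of the α-benzyloxy centre.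

Step 6
Reactants: 9 (2S,3R)-2-(benzyloxy)-3-[4-(benzyloxy)phenyl]-3-[3,5-bis(benzyloxy)phenoxy]propanal
Product: 11 (2R,3R,4S)-3,5,7-tris(benzyloxy)-2-[4-(benzyloxy)phenyl]-4-methoxy-3,4-dihydro-2H-chromene, via dimethyl acetal 10 (not isolated)
Conditions: CSA (cat.), MeOH/CH2Cl2, 0 °C → rt
Reagents that add atoms: methanol (CO)
Why: Acid-catalysed acetalization followed by intramolecular Friedel–Crafts alkylation of the oxocarbenium ion by the ortho carbon of the phloroglucinol-type ether (the known cyclization of 3-aryloxypropanal acetals to 4-alkoxychromans, 6-exo-trig) should close ring C of the top unit; excess methanol traps the C4 cation reversibly anti to the C3 benzyloxy group, so the 4β-methoxy ether is expected, and either C4 epimer would serve in step 13.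

Step 7
Reactants: 3 (4S)-4-benzyl-3-[(benzyloxy)acetyl]-1,3-oxazolidin-2-one; 12 3,4-bis(benzyloxy)benzaldehyde
Product: 13 (4S)-4-benzyl-3-[(2S,3R)-2-(benzyloxy)-3-[3,4-bis(benzyloxy)phenyl]-3-hydroxypropanoyl]-1,3-oxazolidin-2-one
Conditions: Bu2BOTf, Et3N, CH2Cl2, −78 → 0 °C; 12, −78 → 0 °C; then pH 7 buffer, MeOH, H2O2, 0 °C
Reagents that add atoms: none
Why: Evans syn-glycolate aldol as in step 2; the auxiliary-controlled Zimmerman–Traxler chair should set the future C2 and C3 of the middle unit as the syn (2S,3R) pair.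

Step 8
Reactants: 13 (4S)-4-benzyl-3-[(2S,3R)-2-(benzyloxy)-3-[3,4-bis(benzyloxy)phenyl]-3-hydroxypropanoyl]-1,3-oxazolidin-2-one
Product: 14 (2S,3R)-2-(benzyloxy)-3-[3,4-bis(benzyloxy)phenyl]-3-hydroxy-N-methoxy-N-methylpropanamide
Conditions: MeNH(OMe)·HCl, AlMe3, CH2Cl2, −20 → 0 °C; aq. HCl work-up
Reagents that add atoms: N,O-dimethylhydroxylamine hydrochloride (CNOC.Cl)
Why: Weinreb transamidation of the aldol adduct as in step 3; no stereocentre is involved.

Step 9
Reactants: 14 (2S,3R)-2-(benzyloxy)-3-[3,4-bis(benzyloxy)phenyl]-3-hydroxy-N-methoxy-N-methylpropanamide; 7 1,3-bis(benzyloxy)-5-bromobenzene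
Product: 15 (2S,3R)-2-(benzyloxy)-3-[3,4-bis(benzyloxy)phenyl]-3-[3,5-bis(benzyloxy)phenoxy]-N-methoxy-N-methylpropanamide
Conditions: [Pd(allyl)Cl]2 (cat.), RockPhos (cat.), Cs2CO3, toluene, 90 °C
Reagents that add atoms: none
Why: Buchwald-type Pd-catalysed C–O cross-coupling as in step 4; the O1–aryl bond of the middle unit is formed with retention at the future C2 because the carbinol C–O bond is not broken.

Step 10
Reactants: 15 (2S,3R)-2-(benzyloxy)-3-[3,4-bis(benzyloxy)phenyl]-3-[3,5-bis(benzyloxy)phenoxy]-N-methoxy-N-methylpropanamide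
Product: 16 (2S,3R)-2-(benzyloxy)-3-[3,4-bis(benzyloxy)phenyl]-3-[3,5-bis(benzyloxy)phenoxy]propanal
Conditions: iBu2AlH (DIBAL-H), THF, −78 °C; aq. KNaC4H4O6 work-up; used crude
Reagents that add atoms: none
Why: Weinreb amide reduction as in step 5; this puts the future C4 at the aldehyde oxidation level needed for two successive arylations.

Step 11
Reactants: 17 (−)-epicatechin
Product: 18 5,7,3',4'-tetra-O-benzyl-(−)-epicatechin
Conditions: BnBr, K2CO3, DMF, 0 °C → rt
Reagents that add atoms: benzyl bromide (BrCc1ccccc1)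
Why: Williamson etherification of the four phenols with a carbonate base that should leave the much less acidic secondary 3-hydroxyl free; the two stereocentres of the natural product are carried through.

Step 12
Reactants: 16 (2S,3R)-2-(benzyloxy)-3-[3,4-bis(benzyloxy)phenyl]-3-[3,5-bis(benzyloxy)phenoxy]propanal; 18 5,7,3',4'-tetra-O-benzyl-(−)-epicatechin
Product: 20 3-O-benzyl-5,7,3',4'-tetra-O-benzyl-(−)-epicatechin-(4β→8)-5,7,3',4'-tetra-O-benzyl-(−)-epicatechin, via chroman-4-ol 19 (not isolated)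
Conditions: BF3·OEt2 (0.5 equiv), 4 Å MS, CH2Cl2, −78 → −20 °C; 18 in excess (3 equiv)
Reagents that add atoms: none
Why: Proposed new method: BF3 activates the α-benzyloxy aldehyde of 16, whose carbonyl carbon is attacked by an ortho carbon of the tethered 3,5-dibenzyloxyphenyl ether (6-exo-trig Friedel–Crafts hydroxyalkylation; the two ortho carbons are equivalent, so either gives the same chroman-4-ol 19), and 19 should ionize at once to the C4 benzylic cation, which C8 of 18 captures. The closest known reaction types are the acid-mediated cyclization of 3-aryloxypropanals and their acetals to chroman-4-ols and 4-alkoxychromans (and of 3-aryloxypropanoic acids to chroman-4-ones), the double Friedel–Crafts arylation of aldehydes to triarylmethanes, and the Lewis-acid coupling of flavan C4 electrophiles with flavan-3-ols; what is new is their fusion, so that ring C and the interflavan bond grow from one aldehyde carbon. Ring C closes by C4–C4a bond formation, while C2 and C3 come unchanged from 16. The new stereocentre C4 is controlled by the C3 benzyloxy group, which is axial on the half-chair cation when the 2-aryl group is equatorial, so the arene should enter anti to it and give the 3,4-trans (4β) bond typical of 2,3-cis flavan-4-yl cations. The step needs ring closure to outrun intermolecular attack of 18 on the aldehyde (secured by the 1,5-disposition of C4a and the carbonyl carbon and by the triply oxygenated ring), C8 over C6 selectivity in 18 (the usual preference of 5,7-di-O-benzyl flavan-3-ols, here used in excess), and survival of the benzylic C2–O1 ether (the aldehyde is the most Lewis-basic site and the temperature is low).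

Step 13
Reactants: 11 (2R,3R,4S)-3,5,7-tris(benzyloxy)-2-[4-(benzyloxy)phenyl]-4-methoxy-3,4-dihydro-2H-chromene; 20 3-O-benzyl-5,7,3',4'-tetra-O-benzyl-(−)-epicatechin-(4β→8)-5,7,3',4'-tetra-O-benzyl-(−)-epicatechin
Product: 21 trideca-O-benzyl-(−)-epiafzelechin-(4β→8)-(−)-epicatechin-(4β→8)-(−)-epicatechin (only the 3-hydroxyl of the bottom unit free)
Conditions: TMSOTf (cat.), CH2Cl2, −78 °C; 20 in excess (1.5 equiv, remainder recovered); Et3N quench
Reagents that add atoms: none
Why: Lewis-acid-mediated flavan C4–C8 coupling (classical proanthocyanidin chain extension): TMSOTf ionizes the 4-methoxy group of 11 and the cation should be captured by C8 of the upper unit of 20, the most accessible free ring-A position of the dimer, from the face anti to the C3 benzyloxy group, which sets the 4β (3,4-trans) configuration.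

Step 14
Reactants: 21 trideca-O-benzyl-(−)-epiafzelechin-(4β→8)-(−)-epicatechin-(4β→8)-(−)-epicatechin
Product: 22 (−)-epiafzelechin-(4β→8)-(−)-epicatechin-(4β→8)-(−)-epicatechin (CNP0158921.2)
Conditions: H2 (1 atm), Pd(OH)2/C, THF/MeOH/H2O, rt
Reagents that add atoms: none
Why: Hydrogenolysis of all thirteen benzyl ethers (eleven aryl, two alkyl) under neutral conditions, which should touch neither the acid- and base-sensitive interflavan bonds nor any stereocentre.

**Compound list**

1 | (4S)-4-benzyl-1,3-oxazolidin-2-one | O=C1N[C@@H](Cc2ccccc2)CO1 | starting material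
2 | (benzyloxy)acetyl chloride | ClC(=O)COCc1ccccc1 | starting material
3 | (4S)-4-benzyl-3-[(benzyloxy)acetyl]-1,3-oxazolidin-2-one | O=C(COCc1ccccc1)N1C(=O)OC[C@@H]1Cc1ccccc1 | intermediate
4 | 4-(benzyloxy)benzaldehyde | O=Cc1ccc(OCc2ccccc2)cc1 | starting material
5 | (4S)-4-benzyl-3-[(2S,3R)-2-(benzyloxy)-3-[4-(benzyloxy)phenyl]-3-hydroxypropanoyl]-1,3-oxazolidin-2-one | O[C@H](c1ccc(OCc2ccccc2)cc1)[C@H](OCc1ccccc1)C(=O)N1C(=O)OC[C@@H]1Cc1ccccc1 | intermediate
6 | (2S,3R)-2-(benzyloxy)-3-[4-(benzyloxy)phenyl]-3-hydroxy-N-methoxy-N-methylpropanamide | O[C@H](c1ccc(OCc2ccccc2)cc1)[C@H](OCc1ccccc1)C(=O)N(C)OC | intermediate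
7 | 1,3-bis(benzyloxy)-5-bromobenzene | Brc1cc(OCc2ccccc2)cc(OCc2ccccc2)c1 | starting material
8 | (2S,3R)-2-(benzyloxy)-3-[4-(benzyloxy)phenyl]-3-[3,5-bis(benzyloxy)phenoxy]-N-methoxy-N-methylpropanamide | c1c(OCc9ccccc9)cc(OCc9ccccc9)cc1O[C@H](c1ccc(OCc9ccccc9)cc1)[C@H](OCc9ccccc9)C(=O)N(C)OC | intermediate
9 | (2S,3R)-2-(benzyloxy)-3-[4-(benzyloxy)phenyl]-3-[3,5-bis(benzyloxy)phenoxy]propanal | c1c(OCc9ccccc9)cc(OCc9ccccc9)cc1O[C@H](c1ccc(OCc9ccccc9)cc1)[C@H](OCc9ccccc9)C=O | intermediate
10 | 1,3-bis(benzyloxy)-5-{(1R,2S)-2-(benzyloxy)-1-[4-(benzyloxy)phenyl]-3,3-dimethoxypropoxy}benzene (dimethyl acetal of 9, formed in the flask) | c1c(OCc9ccccc9)cc(OCc9ccccc9)cc1O[C@H](c1ccc(OCc9ccccc9)cc1)[C@H](OCc9ccccc9)C(OC)OC | intermediate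
11 | (2R,3R,4S)-3,5,7-tris(benzyloxy)-2-[4-(benzyloxy)phenyl]-4-methoxy-3,4-dihydro-2H-chromene (4β-methoxy-3,5,7,4'-tetra-O-benzylepiafzelechin) | c1c(OCc9ccccc9)cc(OCc9ccccc9)c2c1O[C@H](c1ccc(OCc9ccccc9)cc1)[C@H](OCc9ccccc9)[C@H]2OC | intermediate
12 | 3,4-bis(benzyloxy)benzaldehyde | O=Cc1ccc(OCc2ccccc2)c(OCc2ccccc2)c1 | starting material
13 | (4S)-4-benzyl-3-[(2S,3R)-2-(benzyloxy)-3-[3,4-bis(benzyloxy)phenyl]-3-hydroxypropanoyl]-1,3-oxazolidin-2-one | O[C@H](c1ccc(OCc2ccccc2)c(OCc2ccccc2)c1)[C@H](OCc1ccccc1)C(=O)N1C(=O)OC[C@@H]1Cc1ccccc1 | intermediate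
14 | (2S,3R)-2-(benzyloxy)-3-[3,4-bis(benzyloxy)phenyl]-3-hydroxy-N-methoxy-N-methylpropanamide | O[C@H](c1ccc(OCc2ccccc2)c(OCc2ccccc2)c1)[C@H](OCc1ccccc1)C(=O)N(C)OC | intermediate
15 | (2S,3R)-2-(benzyloxy)-3-[3,4-bis(benzyloxy)phenyl]-3-[3,5-bis(benzyloxy)phenoxy]-N-methoxy-N-methylpropanamide | c1c(OCc9ccccc9)cc(OCc9ccccc9)cc1O[C@H](c1ccc(OCc9ccccc9)c(OCc9ccccc9)c1)[C@H](OCc9ccccc9)C(=O)N(C)OC | intermediate
16 | (2S,3R)-2-(benzyloxy)-3-[3,4-bis(benzyloxy)phenyl]-3-[3,5-bis(benzyloxy)phenoxy]propanal | c1c(OCc9ccccc9)cc(OCc9ccccc9)cc1O[C@H](c1ccc(OCc9ccccc9)c(OCc9ccccc9)c1)[C@H](OCc9ccccc9)C=O | intermediate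
17 | (−)-epicatechin, (2R,3R)-2-(3,4-dihydroxyphenyl)-3,4-dihydro-2H-chromene-3,5,7-triol | O[C@@H]1Cc2c(O)cc(O)cc2O[C@@H]1c1ccc(O)c(O)c1 | starting material
18 | 5,7,3',4'-tetra-O-benzyl-(−)-epicatechin, (2R,3R)-5,7-bis(benzyloxy)-2-[3,4-bis(benzyloxy)phenyl]-3,4-dihydro-2H-chromen-3-ol | O[C@@H]1Cc2c(OCc9ccccc9)cc(OCc9ccccc9)cc2O[C@@H]1c1ccc(OCc9ccccc9)c(OCc9ccccc9)c1 | intermediate
19 | (2R,3R)-3,5,7-tris(benzyloxy)-2-[3,4-bis(benzyloxy)phenyl]-3,4-dihydro-2H-chromen-4-ol (C4 configuration not controlled and without consequence, formed in the flask) | c1c(OCc9ccccc9)cc(OCc9ccccc9)c2c1O[C@H](c1ccc(OCc9ccccc9)c(OCc9ccccc9)c1)[C@H](OCc9ccccc9)C2O | intermediate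
20 | 3-O-benzyl-5,7,3',4'-tetra-O-benzyl-(−)-epicatechin-(4β→8)-5,7,3',4'-tetra-O-benzyl-(−)-epicatechin (nona-O-benzyl dimer, 3-hydroxyl of the lower unit free) | c1c(OCc9ccccc9)cc(OCc9ccccc9)c2c1O[C@H](c1ccc(OCc9ccccc9)c(OCc9ccccc9)c1)[C@H](OCc9ccccc9)[C@H]2c1c(OCc9ccccc9)cc(OCc9ccccc9)c2c1O[C@H](c1ccc(OCc9ccccc9)c(OCc9ccccc9)c1)[C@H](O)C2 | intermediate
21 | trideca-O-benzyl-(−)-epiafzelechin-(4β→8)-(−)-epicatechin-(4β→8)-(−)-epicatechin (3-O-benzyl on the top and middle units, 3-hydroxyl of the bottom unit free) | c1c(OCc9ccccc9)cc(OCc9ccccc9)c2c1O[C@H](c1ccc(OCc9ccccc9)cc1)[C@H](OCc9ccccc9)[C@H]2c1c(OCc9ccccc9)cc(OCc9ccccc9)c2c1O[C@H](c1ccc(OCc9ccccc9)c(OCc9ccccc9)c1)[C@H](OCc9ccccc9)[C@H]2c1c(OCc9ccccc9)cc(OCc9ccccc9)c2c1O[C@H](c1ccc(OCc9ccccc9)c(OCc9ccccc9)c1)[C@H](O)C2 | intermediate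
22 | (−)-epiafzelechin-(4β→8)-(−)-epicatechin-(4β→8)-(−)-epicatechin (CNP0158921.2) | Oc1ccc([C@H]2Oc3cc(O)cc(O)c3[C@H](c3c(O)cc(O)c4c3O[C@H](c3ccc(O)c(O)c3)[C@H](O)[C@H]4c3c(O)cc(O)c4c3O[C@H](c3ccc(O)c(O)c3)[C@H](O)C4)[C@H]2O)cc1 | target

**Step count and risks**

Total steps: 14. Longest linear sequence: 8 steps (1 → 7 → 8 → 9 → 10 → 12 → 13 → 14; the top-unit branch 1 → 2 → 3 → 4 → 5 → 6 → 13 → 14 is equally long).

Steps most likely to fail:

1. Step 12 (proposed new method). What may go wrong: intermolecular hydroxyalkylation of 18 by the aldehyde before ring closure, which would leave the configuration at C4 to an uncontrolled cyclization; ionization of the benzylic C2–O1 ether with loss of the aryloxy group; decay of the C4 cation by proton loss or self-condensation. Fallback with known chemistry, stepwise in place of the cascade: from 16, acid-catalysed cyclization in methanol (CSA, MeOH/CH2Cl2, as in step 6) should pass through the dimethyl acetal 1,3-bis(benzyloxy)-5-{(1R,2S)-2-(benzyloxy)-1-[3,4-bis(benzyloxy)phenyl]-3,3-dimethoxypropoxy}benzene F1 and give the isolable (2R,3R,4S)-3,5,7-tris(benzyloxy)-2-[3,4-bis(benzyloxy)phenyl]-4-methoxy-3,4-dihydro-2H-chromene F2. This 4-methoxyflavan is then coupled with 18 (3 equiv) under the classical conditions for 4-alkoxyflavan electrophiles (TMSOTf, CH2Cl2, −78 °C), which returns to the route at 20.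

2. Step 9 (step 4 is the same reaction in the top series). What may go wrong: β-hydride elimination from the palladium alkoxide, which oxidizes the electron-rich benzylic alcohol to the ketone; slow C–O reductive elimination at the hindered carbinol; retro-aldol cleavage under Cs2CO3 at 90 °C. Fallback, double inversion by two Mitsunobu reactions in place of the metal-catalysed arylation: from 14, 4-nitrobenzoic acid, PPh3 and DIAD (THF, 0 °C) should give the inverted ester (1S,2S)-2-(benzyloxy)-1-[3,4-bis(benzyloxy)phenyl]-3-[methoxy(methyl)amino]-3-oxopropyl 4-nitrobenzoate F3. Methanolysis (K2CO3 cat., MeOH) frees the anti alcohol (2S,3S)-2-(benzyloxy)-3-[3,4-bis(benzyloxy)phenyl]-3-hydroxy-N-methoxy-N-methylpropanamide F4. Mitsunobu etherification of this alcohol with 3,5-bis(benzyloxy)phenol (Bu3P, TMAD, toluene, 0 °C → rt) inverts the centre a second time and returns to the route at 15.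

3. Step 13. What may go wrong: self-condensation of the electrophile through its own free C8 and C6; imperfect site selectivity among the three free ring-A positions of 20 (upper C8, upper C6, lower C6). Fallback, a blocked electrophile in place of the free one: from 11, NBS (CH2Cl2, −78 → 0 °C) should give (2R,3R,4S)-3,5,7-tris(benzyloxy)-2-[4-(benzyloxy)phenyl]-8-bromo-4-methoxy-3,4-dihydro-2H-chromene F5, which cannot self-condense through C8. Its coupling with 20 (TMSOTf, CH2Cl2, −78 °C) should give the 8-bromo derivative (top unit) of trimer 21 F6. Hydrogenolysis (H2, Pd(OH)2/C, Et3N, THF/MeOH/H2O, rt) removes the bromine together with the benzyl groups and returns to the route at 22.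

**Further compounds**

F1 | step 12 | 1,3-bis(benzyloxy)-5-{(1R,2S)-2-(benzyloxy)-1-[3,4-bis(benzyloxy)phenyl]-3,3-dimethoxypropoxy}benzene | c1c(OCc9ccccc9)cc(OCc9ccccc9)cc1O[C@H](c1ccc(OCc9ccccc9)c(OCc9ccccc9)c1)[C@H](OCc9ccccc9)C(OC)OC
F2 | step 12 | (2R,3R,4S)-3,5,7-tris(benzyloxy)-2-[3,4-bis(benzyloxy)phenyl]-4-methoxy-3,4-dihydro-2H-chromene | c1c(OCc9ccccc9)cc(OCc9ccccc9)c2c1O[C@H](c1ccc(OCc9ccccc9)c(OCc9ccccc9)c1)[C@H](OCc9ccccc9)[C@H]2OC
F3 | step 9 | (1S,2S)-2-(benzyloxy)-1-[3,4-bis(benzyloxy)phenyl]-3-[methoxy(methyl)amino]-3-oxopropyl 4-nitrobenzoate | [O-][N+](=O)c1ccc(cc1)C(=O)O[C@@H](c1ccc(OCc9ccccc9)c(OCc9ccccc9)c1)[C@H](OCc9ccccc9)C(=O)N(C)OC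
F4 | step 9 | (2S,3S)-2-(benzyloxy)-3-[3,4-bis(benzyloxy)phenyl]-3-hydroxy-N-methoxy-N-methylpropanamide | O[C@@H](c1ccc(OCc9ccccc9)c(OCc9ccccc9)c1)[C@H](OCc9ccccc9)C(=O)N(C)OC
F5 | step 13 | (2R,3R,4S)-3,5,7-tris(benzyloxy)-2-[4-(benzyloxy)phenyl]-8-bromo-4-methoxy-3,4-dihydro-2H-chromene | Brc1c(OCc9ccccc9)cc(OCc9ccccc9)c2c1O[C@H](c1ccc(OCc9ccccc9)cc1)[C@H](OCc9ccccc9)[C@H]2OC
F6 | step 13 | 8-bromo (top unit) derivative of trideca-O-benzyl-(−)-epiafzelechin-(4β→8)-(−)-epicatechin-(4β→8)-(−)-epicatechin | Brc1c(OCc9ccccc9)cc(OCc9ccccc9)c2c1O[C@H](c1ccc(OCc9ccccc9)cc1)[C@H](OCc9ccccc9)[C@H]2c1c(OCc9ccccc9)cc(OCc9ccccc9)c2c1O[C@H](c1ccc(OCc9ccccc9)c(OCc9ccccc9)c1)[C@H](OCc9ccccc9)[C@H]2c1c(OCc9ccccc9)cc(OCc9ccccc9)c2c1O[C@H](c1ccc(OCc9ccccc9)c(OCc9ccccc9)c1)[C@H](O)C2
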